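Labdane numbering is used. Ring A is treated as a cyclohexene retron: the ring-fusion bond C5–C10 is the dienophile π-bond of an acyclic (E)-enal, and C1–C4, with the gem-dimethyl carbon C4, is 4-methylpenta-1,3-diene. One catalytic enantioselective Diels–Alder reaction forms C1–C10 and C4–C5, creates quaternary C10 and C5, and fixes their trans relationship through the alkene geometry. The precursor, (2E)-3-methylhexa-2,5-dienal, is open-chain; its formyl carbon (C6) and allyl group (C9, C8, C7) are then closed to ring B by Wacker oxidation and aldol condensation, and the resulting C8 ketone directs side-chain attachment at C9 and the final methylenation.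

Key step: step 3

Remark: the enantiofacial sense of the oxazaborolidinium catalyst with an α-unsubstituted enal is assigned by analogy and is to be confirmed on the first run; the (R)-catalyst is equally available if the (S)-catalyst favours the antipode of 6.

Step 1
Reactants: 1 pent-1-en-4-yne
Product: 3 (2E)-3-methylhexa-2,5-dien-1-ol, via alkenylalane 2 (not isolated)
Conditions: AlMe3, Cp2ZrCl2 (zirconocene dichloride, 25 mol %), CH2Cl2, 0 °C → rt; then n-BuLi, THF, −78 °C; (CH2O)n, rt
Reagents that add atoms: trimethylaluminium, C[Al](C)C; formaldehyde (from paraformaldehyde), C=O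
Why: Zirconium-catalysed Negishi carboalumination should add Me–Al syn across the terminal alkyne with methyl on the internal carbon and leave the 1-alkene alone, so hydroxymethylation of the alkenylalanate with retention delivers the (E)-trisubstituted allylic alcohol in which labdane C6 and C9 are trans.

Step 2
Reactants: 3 (2E)-3-methylhexa-2,5-dien-1-ol
Product: 4 (2E)-3-methylhexa-2,5-dienal
Conditions: MnO2 (activated, excess), CH2Cl2, rt
Reagents that add atoms: none
Why: Allylic oxidation with MnO2 is selective for the allylic alcohol and neutral, so the (E)-geometry and the skipped diene should survive.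

Step 3
Reactants: 4 (2E)-3-methylhexa-2,5-dienal; 5 4-methylpenta-1,3-diene
Product: 6 (1S,6R)-2,2,6-trimethyl-6-(prop-2-en-1-yl)cyclohex-3-ene-1-carbaldehyde
Conditions: 5 (5 equiv), (S)-tetrahydro-1-(2-methylphenyl)-3,3-diphenyl-1H,3H-pyrrolo[1,2-c][1,3,2]oxazaborole (20 mol %), HN(SO2CF3)2 (20 mol %), CH2Cl2, −78 → −20 °C
Reagents that add atoms: none
Why: This is a Lewis-acid-catalysed normal-demand Diels–Alder reaction (closest precedents: oxazaborolidinium-catalysed enal–diene cycloadditions and AlCl3-promoted additions of β,β-disubstituted enones to 1-substituted dienes), in which the boron-bound s-trans enal reacts through a concerted but strongly asynchronous transition state led by the bond from the CH2 terminus of 5 to the β-carbon of 4. Ring A is closed by this single intermolecular [4+2] event, suprafacial on both partners, forming labdane C1–C10 and C4–C5 and placing the gem-dimethyl carbon C4 next to C5. The relative configuration of the two new stereocentres (quaternary C10, tertiary C5) is fixed by the (E)-geometry of 4, which puts formyl and allyl trans and so encodes the trans ring fusion, while their absolute configuration is set by the catalyst, which shields one enantioface of the coordinated enal. Regioselectivity follows from the larger HOMO coefficient at the CH2 terminus of 5 and the larger LUMO coefficient at the β-carbon of 4, and is reinforced because the other orientation would join two quaternary carbons. Chemoselectivity for the conjugated C=C bond over the isolated vinyl group is secured by formyl activation alone. The reactive s-cis conformer of 5 is disfavoured by its (Z)-methyl group, so excess diene and the strongest cationic catalyst are used.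

Step 4
Reactants: 6 (1S,6R)-2,2,6-trimethyl-6-(prop-2-en-1-yl)cyclohex-3-ene-1-carbaldehyde
Product: 7 (1S,6S)-2,2,6-trimethyl-6-(2-oxopropyl)cyclohex-3-ene-1-carbaldehyde
Conditions: PdCl2 (10 mol %), CuCl, O2 (1 atm), DMF/H2O (7:1), rt
Reagents that add atoms: water, O
Why: Tsuji–Wacker oxidation should convert the monosubstituted alkene to the methyl ketone with Markovnikov selectivity, while the internal ring alkene and the hindered aldehyde are left alone; no stereocentre is touched.

Step 5
Reactants: 7 (1S,6S)-2,2,6-trimethyl-6-(2-oxopropyl)cyclohex-3-ene-1-carbaldehyde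
Product: 8 (4aS,8aS)-5,5,8a-trimethyl-4a,5,8,8a-tetrahydronaphthalen-2(1H)-one
Conditions: KOH, MeOH, rt → 40 °C
Reagents that add atoms: none
Why: Base-mediated intramolecular aldol condensation (6-enolexo-exo-trig) of the methyl ketone enolate onto the aldehyde, followed by dehydration, should give the trans-fused enone; the aldehyde α-centre is expected to hold because its enolisation would place an exocyclic double bond between two quaternary carbons.

Step 6
Reactants: 8 (4aS,8aS)-5,5,8a-trimethyl-4a,5,8,8a-tetrahydronaphthalen-2(1H)-one; 9 2-(2-bromoethyl)-2-methyl-1,3-dioxolane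
Product: 11 (1R,4aR,8aR)-5,5,8a-trimethyl-1-[2-(2-methyl-1,3-dioxolan-2-yl)ethyl]-4a,5,8,8a-tetrahydronaphthalen-2(1H)-one, via lithium dienolate 10 (not isolated)
Conditions: LiN(i-Pr)2 (LDA), THF, −78 °C; then 9, DMPU, −78 → 0 °C
Reagents that add atoms: none
Why: Kinetic deprotonation of the enone with LDA occurs at the only α′-position (naphthalenone C1, labdane C9) to give the cross-conjugated dienolate, whose SN2 alkylation by the primary bromide should proceed anti to the angular methyl group; 11 is drawn as that epimer, and either epimer is serviceable because step 7 equilibrates this centre.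

Step 7
Reactants: 11 (1R,4aR,8aR)-5,5,8a-trimethyl-1-[2-(2-methyl-1,3-dioxolan-2-yl)ethyl]-4a,5,8,8a-tetrahydronaphthalen-2(1H)-one
Product: 13 (1S,4aR,8aR)-5,5,8a-trimethyl-1-[2-(2-methyl-1,3-dioxolan-2-yl)ethyl]octahydronaphthalen-2(1H)-one, via C1-epimeric saturated ketone 12 (not isolated)
Conditions: H2 (1 atm), 10 % Pd/C, EtOAc, rt; filter; then NaOMe (0.3 equiv), MeOH, rt
Reagents that add atoms: none
Why: Heterogeneous catalytic hydrogenation saturates the enone C3=C4 and the ring alkene C6=C7 without creating stereocentres, and methoxide-mediated enolisation then equilibrates C1 to the equatorial side chain (cis to the angular methyl), the expected thermodynamic, labdane-type configuration.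

Step 8
Reactants: 13 (1S,4aR,8aR)-5,5,8a-trimethyl-1-[2-(2-methyl-1,3-dioxolan-2-yl)ethyl]octahydronaphthalen-2(1H)-one
Product: 14 2-methyl-2-{2-[(1R,4aR,8aR)-5,5,8a-trimethyl-2-methylidenedecahydronaphthalen-1-yl]ethyl}-1,3-dioxolane
Conditions: Ph3PCH3Br, KOt-Bu, toluene, 90 °C
Reagents that add atoms: methyltriphenylphosphonium bromide, C[P+](c1ccccc1)(c1ccccc1)c1ccccc1.[Br-]
Why: Wittig methylenation with Ph3P=CH2 at elevated temperature is the established way to convert hindered α-branched cyclohexanones to exocyclic methylenes; the ketal is inert and C1 is already at its thermodynamic configuration, so the basic conditions should not erode it.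

Step 9
Reactants: 14 2-methyl-2-{2-[(1R,4aR,8aR)-5,5,8a-trimethyl-2-methylidenedecahydronaphthalen-1-yl]ethyl}-1,3-dioxolane
Product: 15 4-[(1R,4aR,8aR)-5,5,8a-trimethyl-2-methylidenedecahydronaphthalen-1-yl]butan-2-one
Conditions: pyridinium p-toluenesulfonate (cat.), THF/H2O (4:1), 50 °C
Reagents that add atoms: water, O
Why: Mild acid-catalysed hydrolysis of the dioxolane (acetal deprotection) liberates the methyl ketone under conditions too weak to isomerise the exocyclic alkene.

Step 10
Reactants: 15 4-[(1R,4aR,8aR)-5,5,8a-trimethyl-2-methylidenedecahydronaphthalen-1-yl]butan-2-one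
Product: 16 ethyl (2E)-3-methyl-5-[(1R,4aR,8aR)-5,5,8a-trimethyl-2-methylidenedecahydronaphthalen-1-yl]pent-2-enoate
Conditions: (EtO)2P(O)CH2CO2Et, NaH, THF, 0 → 60 °C; chromatography
Reagents that add atoms: triethyl phosphonoacetate, CCOC(=O)CP(=O)(OCC)OCC
Why: Horner–Wadsworth–Emmons olefination of the methyl ketone gives the trisubstituted enoate with the (E)-isomer favoured (ester trans to the larger alkyl chain); the minor (Z)-isomer is to be removed by chromatography.

Step 11
Reactants: 16 ethyl (2E)-3-methyl-5-[(1R,4aR,8aR)-5,5,8a-trimethyl-2-methylidenedecahydronaphthalen-1-yl]pent-2-enoate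
Product: 17 (2E)-3-methyl-5-[(1R,4aR,8aR)-5,5,8a-trimethyl-2-methylidenedecahydronaphthalen-1-yl]pent-2-en-1-ol
Conditions: i-Bu2AlH, CH2Cl2, −78 → 0 °C; aq. potassium sodium tartrate
Reagents that add atoms: none
Why: 1,2-Reduction of the α,β-unsaturated ester with i-Bu2AlH gives the allylic alcohol (ent-copalol) without touching either alkene or any stereocentre.

Step 12
Reactants: 17 (2E)-3-methyl-5-[(1R,4aR,8aR)-5,5,8a-trimethyl-2-methylidenedecahydronaphthalen-1-yl]pent-2-en-1-ol
Product: 18 3-{[(2E)-3-methyl-5-[(1R,4aR,8aR)-5,5,8a-trimethyl-2-methylidenedecahydronaphthalen-1-yl]pent-2-en-1-yl]oxy}-3-oxopropanoic acid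
Conditions: 2,2-dimethyl-1,3-dioxane-4,6-dione (Meldrum's acid), toluene, 90 °C
Reagents that add atoms: Meldrum's acid, CC1(C)OC(=O)CC(=O)O1
Why: Thermal acylation of the alcohol by Meldrum's acid (ring-opening with loss of acetone) gives the malonic half-ester directly, with no protecting group and no base that could isomerise the allylic system.

Compound list
1 | pent-1-en-4-yne | C=CCC#C | starting material
2 | dimethyl[(1E)-2-methylpenta-1,4-dien-1-yl]alumane | C=CC/C(C)=C/[Al](C)C | intermediate
3 | (2E)-3-methylhexa-2,5-dien-1-ol | C=CC/C(C)=C/CO | intermediate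
4 | (2E)-3-methylhexa-2,5-dienal | C=CC/C(C)=C/C=O | intermediate
5 | 4-methylpenta-1,3-diene | CC(C)=CC=C | starting material
6 | (1S,6R)-2,2,6-trimethyl-6-(prop-2-en-1-yl)cyclohex-3-ene-1-carbaldehyde | O=C[C@@H]1C(C)(C)C=CC[C@@]1(C)CC=C | intermediate
7 | (1S,6S)-2,2,6-trimethyl-6-(2-oxopropyl)cyclohex-3-ene-1-carbaldehyde | O=C[C@@H]1C(C)(C)C=CC[C@@]1(C)CC(C)=O | intermediate
8 | (4aS,8aS)-5,5,8a-trimethyl-4a,5,8,8a-tetrahydronaphthalen-2(1H)-one | O=C1C=C[C@@H]2C(C)(C)C=CC[C@@]2(C)C1 | intermediate
9 | 2-(2-bromoethyl)-2-methyl-1,3-dioxolane | CC1(CCBr)OCCO1 | starting material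
10 | lithium (4aR,8aR)-5,5,8a-trimethyl-4a,5,8,8a-tetrahydronaphthalen-2-olate | [Li]OC1C=C[C@@H]2C(C)(C)C=CC[C@@]2(C)C=1 | intermediate
11 | (1R,4aR,8aR)-5,5,8a-trimethyl-1-[2-(2-methyl-1,3-dioxolan-2-yl)ethyl]-4a,5,8,8a-tetrahydronaphthalen-2(1H)-one | O=C1C=C[C@@H]2C(C)(C)C=CC[C@@]2(C)[C@H]1CCC1(C)OCCO1 | intermediate
12 | (1R,4aR,8aR)-5,5,8a-trimethyl-1-[2-(2-methyl-1,3-dioxolan-2-yl)ethyl]octahydronaphthalen-2(1H)-one | O=C1CC[C@@H]2C(C)(C)CCC[C@@]2(C)[C@H]1CCC1(C)OCCO1 | intermediate
13 | (1S,4aR,8aR)-5,5,8a-trimethyl-1-[2-(2-methyl-1,3-dioxolan-2-yl)ethyl]octahydronaphthalen-2(1H)-one | O=C1CC[C@@H]2C(C)(C)CCC[C@@]2(C)[C@@H]1CCC1(C)OCCO1 | intermediate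
14 | 2-methyl-2-{2-[(1R,4aR,8aR)-5,5,8a-trimethyl-2-methylidenedecahydronaphthalen-1-yl]ethyl}-1,3-dioxolane | C=C1CC[C@@H]2C(C)(C)CCC[C@@]2(C)[C@@H]1CCC1(C)OCCO1 | intermediate
15 | 4-[(1R,4aR,8aR)-5,5,8a-trimethyl-2-methylidenedecahydronaphthalen-1-yl]butan-2-one | C=C1CC[C@@H]2C(C)(C)CCC[C@@]2(C)[C@@H]1CCC(C)=O | intermediate
16 | ethyl (2E)-3-methyl-5-[(1R,4aR,8aR)-5,5,8a-trimethyl-2-methylidenedecahydronaphthalen-1-yl]pent-2-enoate | C=C1CC[C@@H]2C(C)(C)CCC[C@@]2(C)[C@@H]1CC/C(C)=C/C(=O)OCC | intermediate
17 | (2E)-3-methyl-5-[(1R,4aR,8aR)-5,5,8a-trimethyl-2-methylidenedecahydronaphthalen-1-yl]pent-2-en-1-ol (ent-copalol) | C=C1CC[C@@H]2C(C)(C)CCC[C@@]2(C)[C@@H]1CC/C(C)=C/CO | intermediate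
18 | 3-{[(2E)-3-methyl-5-[(1R,4aR,8aR)-5,5,8a-trimethyl-2-methylidenedecahydronaphthalen-1-yl]pent-2-en-1-yl]oxy}-3-oxopropanoic acid | C=C1CC[C@@H]2C(C)(C)CCC[C@@]2(C)[C@@H]1CC/C(C)=C/COC(=O)CC(=O)O | target

Total step count: 12. Longest linear sequence: 12 steps (from 1; 5 and 9 are commercial).

Steps most likely to fail

Step 3. The cycloaddition may be too slow, because the enal is β,β-disubstituted and the reactive s-cis conformer of the diene is disfavoured. Cationic oligomerisation of the diene, a stepwise pathway that erodes the trans relationship, or weak enantiofacial discrimination may also intervene. The fallback sets out from 4 and comes back at 6, and forms the same two bonds in one operation through a cationic, auxiliary-controlled cycloaddition. Acetalisation of 4 with anti-2,4-bis(trimethylsilyloxy)pentane (enantiomer chosen for the configuration of 6) and catalytic Me3SiOTf in CH2Cl2 at −78 °C should give trans-4,6-dimethyl-2-[(1E)-2-methylpenta-1,4-dien-1-yl]-1,3-dioxane F1. With CF3SO3H (cat.) in CH2Cl2 at −78 °C, F1 opens to a vinyl-substituted oxocarbenium ion, a far stronger dienophile than the neutral enal, which adds 5 in an ionic Diels–Alder reaction. The acetal recloses to trans-4,6-dimethyl-2-[(1S,6R)-2,2,6-trimethyl-6-(prop-2-en-1-yl)cyclohex-3-en-1-yl]-1,3-dioxane F2. Its diastereomers are separated by chromatography, so the auxiliary also acts as a resolving handle. Hydrolysis with pyridinium p-toluenesulfonate in THF/H2O returns 6.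

Step 6. C-alkylation at a neopentyl-type enolate carbon may be slow, so that proton transfer between enolate and product and elimination of HBr from the electrophile compete. The fallback sets out from 8 and comes back at 11, replacing the SN2 alkylation by a conjugate addition. Kinetic enolisation and silylation (LDA, Me3SiCl, THF, −78 °C) should give trimethyl{[(4aR,8aR)-5,5,8a-trimethyl-4a,5,8,8a-tetrahydronaphthalen-2-yl]oxy}silane F3. TiCl4-mediated Mukaiyama–Michael addition of F3 to but-3-en-2-one (CH2Cl2, −78 °C) should give (1R,4aR,8aR)-5,5,8a-trimethyl-1-(3-oxobutyl)-4a,5,8,8a-tetrahydronaphthalen-2(1H)-one F4. The trans ring fusion disfavours the boat needed for a second, intramolecular Michael addition. Chemoselective ketalisation of the saturated methyl ketone of F4 in the presence of the enone (1,2-bis(trimethylsilyloxy)ethane, catalytic Me3SiOTf, CH2Cl2, −78 °C) then gives 11.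

Step 10. The olefination of a methyl ketone may show incomplete (E)-selectivity, which costs material and requires separation of geometric isomers. The fallback sets out from 15 and comes back at 17, bypassing 16, and builds the trisubstituted alkene stereospecifically. Kinetic enolisation and phosphorylation (LDA; ClP(O)(OEt)2, THF, −78 °C) should give diethyl 4-[(1R,4aR,8aR)-5,5,8a-trimethyl-2-methylidenedecahydronaphthalen-1-yl]but-1-en-2-yl phosphate F5. Elimination with further LDA gives the terminal alkyne (1R,4aR,8aR)-1-(but-3-yn-1-yl)-5,5,8a-trimethyl-2-methylidenedecahydronaphthalene F6. Zirconium-catalysed carboalumination (AlMe3, Cp2ZrCl2, CH2Cl2), which leaves the 1,1-disubstituted exocyclic alkene alone, gives dimethyl{(1E)-2-methyl-4-[(1R,4aR,8aR)-5,5,8a-trimethyl-2-methylidenedecahydronaphthalen-1-yl]but-1-en-1-yl}alumane F7. Treatment with n-BuLi and then (CH2O)n delivers 17 with the (E)-geometry fixed by syn addition.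

Further compounds
F1 | step 3 | trans-4,6-dimethyl-2-[(1E)-2-methylpenta-1,4-dien-1-yl]-1,3-dioxane (auxiliary drawn without its configuration here and in F2) | C=CC/C(C)=C/C1OC(C)CC(C)O1
F2 | step 3 | trans-4,6-dimethyl-2-[(1S,6R)-2,2,6-trimethyl-6-(prop-2-en-1-yl)cyclohex-3-en-1-yl]-1,3-dioxane | C1(OC(C)CC(C)O1)[C@@H]1C(C)(C)C=CC[C@@]1(C)CC=C
F3 | step 6 | trimethyl{[(4aR,8aR)-5,5,8a-trimethyl-4a,5,8,8a-tetrahydronaphthalen-2-yl]oxy}silane | C[Si](C)(C)OC1C=C[C@@H]2C(C)(C)C=CC[C@@]2(C)C=1
F4 | step 6 | (1R,4aR,8aR)-5,5,8a-trimethyl-1-(3-oxobutyl)-4a,5,8,8a-tetrahydronaphthalen-2(1H)-one | O=C1C=C[C@@H]2C(C)(C)C=CC[C@@]2(C)[C@H]1CCC(C)=O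
F5 | step 10 | diethyl 4-[(1R,4aR,8aR)-5,5,8a-trimethyl-2-methylidenedecahydronaphthalen-1-yl]but-1-en-2-yl phosphate | C=C1CC[C@@H]2C(C)(C)CCC[C@@]2(C)[C@@H]1CCC(=C)OP(=O)(OCC)OCC
F6 | step 10 | (1R,4aR,8aR)-1-(but-3-yn-1-yl)-5,5,8a-trimethyl-2-methylidenedecahydronaphthalene | C=C1CC[C@@H]2C(C)(C)CCC[C@@]2(C)[C@@H]1CCC#C
F7 | step 10 | dimethyl{(1E)-2-methyl-4-[(1R,4aR,8aR)-5,5,8a-trimethyl-2-methylidenedecahydronaphthalen-1-yl]but-1-en-1-yl}alumane | C=C1CC[C@@H]2C(C)(C)CCC[C@@]2(C)[C@@H]1CC/C(C)=C/[Al](C)C
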